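## Analysis of the target

The target 13 is a flavone: a 4H-chromen-4-one (benzo ring A fused to pyranone ring C) with a para-substituted phenyl ring B on C2. Oxygen sits on C3 (methyl ether), C5 (free hydroxyl, hydrogen-bonded to the C4 carbonyl), C7 (methyl ether) and C4′ (3-methylbut-2-enyl, i.e. prenyl, ether). There is no stereocentre and no stereogenic double bond, so the problems are only regiochemical and chemoselective. The fragile group is the aryl prenyl ether: acids ionise it, its trisubstituted alkene reacts with halogens, quinones and SeO2, and on heating it can migrate to carbon. The 3-methoxy group, an enol ether conjugated to C4=O, is the next weakest point, towards Lewis acids. The difficulty is to place four oxygens carrying three different substituents, in particular to tell O5 from O7, and to reach the 3-oxygenated flavone oxidation level without harming the prenyl ether. The strategy rests on ring A: C5, C7 and C8a bear oxygen in a 1,3,5-relationship and C4a bears the acyl carbon C4. This is the pattern left when a chain with carbonyls on alternate carbons (C5–C6–C7–C8–C8a–C4a–C4) is folded by forming the C4a–C5 bond. The ring so formed is a symmetric 2,4,6-trihydroxyphenyl ketone, so O5 and O7 need not be distinguished until the flavone exists, where chelation of O5 does it.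

## Retrosynthetic reasoning

**13 to 11 and 12.** The O4′–CH2 bond of the prenyl ether is cut first, giving 5-hydroxy-2-(4-hydroxyphenyl)-3,7-dimethoxy-4H-chromen-4-one 11 and prenyl bromide 12. The prenyl ether is the group least likely to survive the oxidation that aromatises ring C, so it is attached last. In 11 the two free hydroxyls differ sharply: O5 is locked in a hydrogen bond to C4=O and O4′ is an ordinary phenol. The forward step only has to mono-alkylate O4′.

**11 to 10.** The O4′–H is traced back to a benzyl ether in 2-[4-(benzyloxy)phenyl]-5-hydroxy-3,7-dimethoxy-4H-chromen-4-one 10. Benzyl stands in for prenyl from the first step onward. It tolerates strong base, alkoxide and halogen oxidants, and hydrogenolysis removes it without touching the tetrasubstituted C2=C3 bond.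

**10 to 9.** The O7–CH3 bond is cut, leading to 2-[4-(benzyloxy)phenyl]-5,7-dihydroxy-3-methoxy-4H-chromen-4-one 9. Methylation is placed at the flavone stage because only there is O5 deactivated by chelation, while O7 is the most acidic phenol. With O4′ blocked, one equivalent of methylating agent has a single reactive site.

**9 to 7 through 8.** The O1–C2 bond is cut and C2–C3 is taken back to the saturated level, revealing the chalcone (Z)-3-[4-(benzyloxy)phenyl]-2-methoxy-1-(2,4,6-trihydroxyphenyl)prop-2-en-1-one 7 by way of the flavanone 8. Ring A of 7 is symmetric, so either ortho hydroxyl closes ring C to the same product. The methoxy group already sits on the carbon that becomes C3, so no separate C3 oxygenation is needed. The forward reaction is an oxa-Michael closure followed by loss of two hydrogens.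

**7 to 5 through 6.** The C4a–C5 bond is cut. This is the bond a Claisen condensation makes, and cutting it unravels ring A into the open-chain methyl 3,5,7-trioxo ester 6. The chain is stored as the pyrone 6-[(Z)-4-[4-(benzyloxy)phenyl]-3-methoxy-2-oxobut-3-en-1-yl]-4-hydroxy-2H-pyran-2-one 5, in which three of the four chain carbonyls are masked. The gain is that ring A with all three oxygens comes from one commodity heterocycle, with no aromatic substitution and no protecting group on ring A. The forward step has to open the lactone with an alkoxide and make the C6 methylene attack the ester carbon (Claisen), not let C2 attack the C7 ketone (aldol).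

**5 to 3 and 4.** The bond between the side-chain methylene and the ketone carbon (chain C6–C7) is cut. This gives 4-hydroxy-6-methyl-2H-pyran-2-one 4, whose methyl carbon is nucleophilic in the dianion, and methyl (Z)-3-[4-(benzyloxy)phenyl]-2-methoxyprop-2-enoate 3 as the acyl donor. The forward reaction must be a 1,2-acylation at carbon.

**3 to 1 and 2.** The C=C bond of the acrylate is cut to 4-(benzyloxy)benzaldehyde 1 and methyl 2-methoxyacetate 2. An ester aldol condensation sets the C2–C3 bond of the future flavone and brings in the C3 oxygen as its methyl ether.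

## Alternatives that were turned down

**Alternative 1:** Ring C is disconnected by removing C3 as a one-carbon unit, which leads back to the 3-silyloxybenzofuran A2 (3,4-bis(tert-butyldimethylsilyloxy)-2-[4-(tert-butyldimethylsilyloxy)phenyl]-6-methoxy-1-benzofuran).
- Forward key step: the carbene released from diazirine A3 (3-chloro-3-methoxy-3H-diazirine) adds to the C2=C3 bond of A2. The cyclopropane opens with loss of chloride and of the enol silyl group, inserting the methoxy-bearing carbon and giving the flavone A1 (5-(tert-butyldimethylsilyloxy)-2-[4-(tert-butyldimethylsilyloxy)phenyl]-3,7-dimethoxy-4H-chromen-4-one).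
- For it: C3, its methoxy group and the flavone oxidation level arrive in one operation, so no dehydrogenation is needed. Desilylation of A1 would give 11 and join the last step of the chosen route. On this point it is stronger.
- Against it: the carbene is ambiphilic and adds slowly to very electron-rich, tetrasubstituted π bonds. The bond in A2 is part of an aromatic furan flanked by an aryl and a bulky silyloxy group. A3 is a shock-sensitive reagent that must be made fresh. A2 needs a 2-arylbenzofuran-3-one in which the two ring A oxygens are already differentiated, and its enol ether is prone to autoxidation at C2.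
- Comparison: the chosen route is no shorter in the end game, but it relies on a ring-forming reaction type with direct analogy and differentiates O5 from O7 late, by chelation.

**Alternative 2:** The O1–C8a bond is disconnected, leading to the diketone A5 (1-(2,6-difluoro-4-methoxyphenyl)-2-methoxy-3-[4-(3-methylbut-2-enyloxy)phenyl]propane-1,3-dione).
- Forward key step: with a carbonate base in a dipolar aprotic solvent the enolate oxygen displaces one of the two equivalent ortho fluorides, giving A4 (5-fluoro-3,7-dimethoxy-2-[4-(3-methylbut-2-enyloxy)phenyl]-4H-chromen-4-one).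
- For it: the two fluorides are equivalent, so there is no regiochemistry. Both methyl ethers are in place from the start, ring C forms at the flavone oxidation level, and the conditions are mild enough to carry the prenyl ether throughout. The ring closure itself is more certain than a Claisen fold, and the route is probably shorter.
- Against it: the fluorine is a placeholder that must be exchanged for hydroxyl on the finished chromone. Oxygen nucleophiles strong enough for that can also add to C2 and open ring C. Making A5 means C-acylating an α-methoxy ketone enolate with a doubly ortho-substituted aroyl unit, where O-acylation competes, and it needs a specialised fluorinated building block.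
- Comparison: the chosen route concedes step count and protecting-group economy. It offers in return all three ring A oxygens from the chain itself, no late substitution on a base-sensitive chromone, and commodity starting materials.

**Alternative 3:** The C4–C4a bond is disconnected, leading to the acid A7 ((E)-3-[4-(benzyloxy)phenyl]-3-(3,5-dimethoxyphenoxy)-2-methoxyprop-2-enoic acid).
- Forward key step: after activation of the carboxyl group as a mixed anhydride, the acylium equivalent attacks an ortho carbon of the symmetric 3,5-dimethoxyphenoxy ring and gives A6 (2-[4-(benzyloxy)phenyl]-3,5,7-trimethoxy-4H-chromen-4-one).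
- For it: the accepting ring is symmetric and highly activated, and six-membered Friedel–Crafts acylation onto it is dependable, more so than the fold chosen here. The flavone oxidation level is reached directly.
- Against it: A7 is a tetrasubstituted β-aryloxy-α-methoxyacrylic acid that needs the aryloxy group cis to the carboxyl. Its preparation adds steps. The acidic closure excludes the prenyl ether, as in the chosen route. A6 then needs the 5-methyl ether cleaved selectively in the presence of the 3- and 7-methyl ethers, and the 3-methoxy group next to the same carbonyl is the next most labile.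
- Comparison: the length is similar. The chosen route ends by selective alkylation of free hydroxyls, which is easier to control than selective dealkylation of three methyl ethers.

Key step: step 3

Remark on the chemistry: the 4′-oxygen is carried as a benzyl ether through the key step and the prenyl group is attached last, because an aryl prenyl ether is not expected to survive the iodine-mediated dehydrogenation that completes ring C. 4-(Benzyloxy)benzaldehyde and Mg(OMe)2 in methanol are taken as purchasable.

## Route

Step 1
Reactants: 1 4-(benzyloxy)benzaldehyde; 2 methyl 2-methoxyacetate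
Product: 3 methyl (Z)-3-[4-(benzyloxy)phenyl]-2-methoxyprop-2-enoate
Conditions: NaOMe (1.5 equiv), 2 (3 equiv), THF–MeOH, 0 °C → 60 °C
Reagents that add atoms: none
Why: Claisen-type ester aldol condensation: the enolate of 2 adds to the non-enolisable aldehyde 1 and the aldolate loses hydroxide by E1cB. The alkene should settle as the Z isomer (aryl trans to the ester, cis to the methoxy group), and the excess of 2 absorbs the hydroxide that is released.

Step 2
Reactants: 3 methyl (Z)-3-[4-(benzyloxy)phenyl]-2-methoxyprop-2-enoate; 4 4-hydroxy-6-methyl-2H-pyran-2-one
Product: 5 6-[(Z)-4-[4-(benzyloxy)phenyl]-3-methoxy-2-oxobut-3-en-1-yl]-4-hydroxy-2H-pyran-2-one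
Conditions: 4 (2.1 equiv), LiN(iPr)2 (4.3 equiv), THF, −78 → 0 °C; then 3, −78 °C → rt; aq. HCl
Reagents that add atoms: none
Why: Dianion C-acylation (Claisen condensation): after the 4-hydroxyl, the 6-methyl group of 4 is deprotonated to a vinylogous enolate that attacks the ester carbonyl of 3. The product is deprotonated at once by the second equivalent of dianion, which stops further addition. The α-methoxy and p-alkoxyaryl groups make the β-carbon of 3 a poor Michael acceptor, so 1,2-attack should prevail.

Step 3
Reactants: 5 6-[(Z)-4-[4-(benzyloxy)phenyl]-3-methoxy-2-oxobut-3-en-1-yl]-4-hydroxy-2H-pyran-2-one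
Product: 7 (Z)-3-[4-(benzyloxy)phenyl]-2-methoxy-1-(2,4,6-trihydroxyphenyl)prop-2-en-1-one, via magnesium-chelated methyl 3,5,7-trioxo ester 6 (not isolated)
Conditions: Mg(OMe)2 (8 equiv), MeOH, reflux; then cold 1 M HCl
Reagents that add atoms: none
Why: Methoxide adds to the lactone carbonyl of 5 and opens the pyrone to the magnesium-chelated triketo ester 6 (ester C1, ketones C3, C5, C7). The C6 carbon, centre of the C5/C7 diketonate, then attacks the ester carbonyl C1, methoxide leaves, and the cyclohexanetrione tautomerises to the acylphloroglucinol 7; this aromatisation makes the step irreversible. The closest known reaction type is the biomimetic Claisen (Dieckmann-type) cyclisation of 3,5,7-triketo esters and of 6-(2-oxoalkyl)-4-hydroxy-2-pyrones to acylphloroglucinols, the laboratory counterpart of chalcone synthase folding. Ring A closes by six-membered exo-trig attack on the ester carbonyl; the nucleophilic carbon C6 becomes a ring atom, and its enolate double bond may lie towards C7 (outside the new ring) or towards C5 (inside it), both being allowed modes. No stereocentre is formed, and the Z enol ether is the stable geometry under equilibrating conditions. The selectivity needed is Claisen closure (C6 on C1) over aldol closure (C2 on the C7 ketone, which would give a resorcylate). It is secured because magnesium binds the C5/C7 diketonate, which makes C6 the carbon nucleophile and removes C7 as an electrophile, while the anhydrous alkoxide medium keeps C1 as an ester and leaves the less acidic C2 largely protonated. The benzyl ether and the α-methoxy enone are inert to methoxide, whose conjugate addition is reversible and disfavoured by the two donor groups. Any 7 that closes to flavanone 8 during work-up is carried on, since step 4 passes through 8.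

Step 4
Reactants: 7 (Z)-3-[4-(benzyloxy)phenyl]-2-methoxy-1-(2,4,6-trihydroxyphenyl)prop-2-en-1-one
Product: 9 2-[4-(benzyloxy)phenyl]-5,7-dihydroxy-3-methoxy-4H-chromen-4-one, via racemic trans-3-methoxyflavanone 8 (not isolated)
Conditions: pyridine, 90 °C; then I2 (1.1 equiv), 90 °C; aq. Na2S2O3
Reagents that add atoms: none
Why: Hot pyridine should close ring C by 6-endo-trig oxa-Michael addition of either of the two equivalent ortho phenols to the β-carbon, giving 8 as the trans racemate (thermodynamic; C3 is epimerisable and both transient stereocentres are erased in the same flask). Iodine then iodinates C3 through the enol, and loss of HI, helped by the 3-methoxy group and the p-alkoxyphenyl group at C2, gives the flavone. This is the iodine–pyridine dehydrogenation of 5-hydroxyflavanones, which tolerates free phenols and a benzyl ether.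

Step 5
Reactants: 9 2-[4-(benzyloxy)phenyl]-5,7-dihydroxy-3-methoxy-4H-chromen-4-one
Product: 10 2-[4-(benzyloxy)phenyl]-5-hydroxy-3,7-dimethoxy-4H-chromen-4-one
Conditions: MeI (1.1 equiv), K2CO3 (1.2 equiv), acetone, 40 °C
Reagents that add atoms: methyl iodide, CI
Why: Williamson methylation: the 7-hydroxyl, para to the C4 carbonyl, is the most acidic phenol, the 5-hydroxyl is held in a hydrogen bond to C4=O, and O4′ is blocked. One equivalent of MeI should therefore alkylate O7 only.

Step 6
Reactants: 10 2-[4-(benzyloxy)phenyl]-5-hydroxy-3,7-dimethoxy-4H-chromen-4-one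
Product: 11 5-hydroxy-2-(4-hydroxyphenyl)-3,7-dimethoxy-4H-chromen-4-one
Conditions: H2 (1 atm), 10% Pd/C, EtOAc–THF, rt
Reagents that add atoms: none
Why: Hydrogenolysis of the benzyl aryl ether over palladium on carbon. The tetrasubstituted C2=C3 bond and the vinylogous ester carbonyl of the flavone are not expected to be reduced at 1 atm and room temperature.

Step 7
Reactants: 11 5-hydroxy-2-(4-hydroxyphenyl)-3,7-dimethoxy-4H-chromen-4-one; 12 1-bromo-3-methylbut-2-ene (prenyl bromide)
Product: 13 5-hydroxy-3,7-dimethoxy-2-[4-(3-methylbut-2-enyloxy)phenyl]-4H-chromen-4-one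
Conditions: 12 (1.2 equiv), K2CO3 (1.5 equiv), acetone, reflux
Reagents that add atoms: none
Why: Williamson etherification: the 4′-phenoxide displaces the allylic bromide by SN2 while the chelated 5-hydroxyl stays untouched under K2CO3 in acetone. The mild base and low temperature avoid C-prenylation and Claisen rearrangement.

## Compound list

1 | 4-(benzyloxy)benzaldehyde | O=Cc1ccc(OCc2ccccc2)cc1 | starting material
2 | methyl 2-methoxyacetate | COCC(=O)OC | starting material
3 | methyl (Z)-3-[4-(benzyloxy)phenyl]-2-methoxyprop-2-enoate | CO/C(C(=O)OC)=C\c1ccc(OCc2ccccc2)cc1 | intermediate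
4 | 4-hydroxy-6-methyl-2H-pyran-2-one | Cc1cc(O)cc(=O)o1 | starting material
5 | 6-[(Z)-4-[4-(benzyloxy)phenyl]-3-methoxy-2-oxobut-3-en-1-yl]-4-hydroxy-2H-pyran-2-one | CO/C(C(=O)Cc1cc(O)cc(=O)o1)=C\c1ccc(OCc2ccccc2)cc1 | intermediate
6 | methyl (Z)-9-[4-(benzyloxy)phenyl]-8-methoxy-3,5,7-trioxonon-8-enoate (magnesium chelate in the flask, not isolated) | COC(=O)CC(=O)CC(=O)CC(=O)/C(OC)=C/c1ccc(OCc2ccccc2)cc1 | intermediate
7 | (Z)-3-[4-(benzyloxy)phenyl]-2-methoxy-1-(2,4,6-trihydroxyphenyl)prop-2-en-1-one | CO/C(C(=O)c1c(O)cc(O)cc1O)=C\c1ccc(OCc2ccccc2)cc1 | intermediate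
8 | rac-(2R,3R)-2-[4-(benzyloxy)phenyl]-5,7-dihydroxy-3-methoxy-2,3-dihydro-4H-chromen-4-one (trans racemate, one enantiomer drawn, not isolated) | CO[C@H]1C(=O)c2c(O)cc(O)cc2O[C@@H]1c1ccc(OCc2ccccc2)cc1 | intermediate
9 | 2-[4-(benzyloxy)phenyl]-5,7-dihydroxy-3-methoxy-4H-chromen-4-one | COc1c(-c2ccc(OCc3ccccc3)cc2)oc2cc(O)cc(O)c2c1=O | intermediate
10 | 2-[4-(benzyloxy)phenyl]-5-hydroxy-3,7-dimethoxy-4H-chromen-4-one | COc1cc(O)c2c(=O)c(OC)c(-c3ccc(OCc4ccccc4)cc3)oc2c1 | intermediate
11 | 5-hydroxy-2-(4-hydroxyphenyl)-3,7-dimethoxy-4H-chromen-4-one | COc1cc(O)c2c(=O)c(OC)c(-c3ccc(O)cc3)oc2c1 | intermediate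
12 | 1-bromo-3-methylbut-2-ene (prenyl bromide) | CC(C)=CCBr | starting material
13 | 5-hydroxy-3,7-dimethoxy-2-[4-(3-methylbut-2-enyloxy)phenyl]-4H-chromen-4-one | COc1cc(O)c2c(=O)c(OC)c(-c3ccc(OCC=C(C)C)cc3)oc2c1 | target

## Step count and least certain steps

Total step count: 7. Longest linear sequence: 7 steps (1 → 3 → 5 → 7 → 9 → 10 → 11 → 13).

**Step 3 (key step).** The chain may fold the other way: the C2 methylene adds to the C7 ketone (aldol) and dehydration leads to a resorcylate. The opened ester may also re-lactonise on work-up if the magnesium chelate is too stable to cyclise, and methoxide may cleave the chain at C7 by retro-Claisen attack.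
Fallback: the fold is given up and 7 is assembled from aldehyde 1 by Claisen–Schmidt condensation. Hoesch acylation of phloroglucinol with methoxyacetonitrile (ZnCl2, HCl, ether; then hot water) should give 2-methoxy-1-(2,4,6-trihydroxyphenyl)ethan-1-one F1. Chloromethyl methyl ether (2 equiv) and diisopropylethylamine should protect the two non-chelated hydroxyls to give 1-[2-hydroxy-4,6-bis(methoxymethoxy)phenyl]-2-methoxyethan-1-one F2. Condensation of F2 with 1 (KOH, EtOH, rt) should give (Z)-3-[4-(benzyloxy)phenyl]-1-[2-hydroxy-4,6-bis(methoxymethoxy)phenyl]-2-methoxyprop-2-en-1-one F3. Mild HCl in methanol removes both acetals and the sequence returns at 7; any material that has closed to 8 is equally usable in step 4.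

**Step 2.** The acylation may stall through poor solubility of the dianion of 4 or through proton transfer from the product to unreacted dianion. Conjugate addition to the acrylate remains possible.
Fallback: starting from ester 3, the chain is built from the ketone end. Acylation of the dianion of pentane-2,4-dione (LiN(iPr)2, 2 equiv, THF) with 3 should give (Z)-8-[4-(benzyloxy)phenyl]-7-methoxyoct-7-ene-2,4,6-trione F4. Its trianion (LiN(iPr)2, 3 equiv) should be carboxylated at the terminal methyl by CO2 to give (Z)-9-[4-(benzyloxy)phenyl]-8-methoxy-3,5,7-trioxonon-8-enoic acid F5. Cold acetic anhydride should lactonise F5, and the sequence returns at pyrone 5.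

**Step 4.** Iodine may substitute ring A at C6 or C8 in competition with C3, and enolisation at the tertiary, alkoxy-substituted C3 may be slow, so dehydrogenation may be incomplete.
Fallback: from 7, ring closure with NaOAc in refluxing ethanol and isolation of 8. Acetylation (Ac2O, pyridine, 4-dimethylaminopyridine) should give rac-(2R,3R)-2-[4-(benzyloxy)phenyl]-3-methoxy-4-oxo-3,4-dihydro-2H-chromene-5,7-diyl diacetate F6, whose ring A is deactivated. Hydride abstraction at C2 with DDQ in refluxing dioxane should give 2-[4-(benzyloxy)phenyl]-3-methoxy-4-oxo-4H-chromene-5,7-diyl diacetate F7. Methanolysis (K2CO3, MeOH) returns at 9.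

**Step 1.** The hydroxide released may saponify the product ester or stop the reaction at the aldol stage, and the aldehyde may undergo Cannizzaro disproportionation.
Fallback: from 1, Horner–Wadsworth–Emmons olefination with commercial methyl 2-(dimethoxyphosphoryl)-2-methoxyacetate (NaH, THF, 0 °C) returns at 3 under non-hydrolytic conditions. A Z/E mixture would be acceptable, because the alkene geometry disappears when ring C closes.

## Further compounds

F1 | step 3 | 2-methoxy-1-(2,4,6-trihydroxyphenyl)ethan-1-one | COCC(=O)c1c(O)cc(O)cc1O
F2 | step 3 | 1-[2-hydroxy-4,6-bis(methoxymethoxy)phenyl]-2-methoxyethan-1-one | COCOc1cc(O)c(C(=O)COC)c(OCOC)c1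
F3 | step 3 | (Z)-3-[4-(benzyloxy)phenyl]-1-[2-hydroxy-4,6-bis(methoxymethoxy)phenyl]-2-methoxyprop-2-en-1-one | CO/C(C(=O)c1c(O)cc(OCOC)cc1OCOC)=C\c1ccc(OCc2ccccc2)cc1
F4 | step 2 | (Z)-8-[4-(benzyloxy)phenyl]-7-methoxyoct-7-ene-2,4,6-trione | CC(=O)CC(=O)CC(=O)/C(OC)=C/c1ccc(OCc2ccccc2)cc1
F5 | step 2 | (Z)-9-[4-(benzyloxy)phenyl]-8-methoxy-3,5,7-trioxonon-8-enoic acid | OC(=O)CC(=O)CC(=O)CC(=O)/C(OC)=C/c1ccc(OCc2ccccc2)cc1
F6 | step 4 | rac-(2R,3R)-2-[4-(benzyloxy)phenyl]-3-methoxy-4-oxo-3,4-dihydro-2H-chromene-5,7-diyl diacetate | CO[C@H]1C(=O)c2c(OC(C)=O)cc(OC(C)=O)cc2O[C@@H]1c1ccc(OCc2ccccc2)cc1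
F7 | step 4 | 2-[4-(benzyloxy)phenyl]-3-methoxy-4-oxo-4H-chromene-5,7-diyl diacetate | COc1c(-c2ccc(OCc3ccccc3)cc2)oc2cc(OC(C)=O)cc(OC(C)=O)c2c1=O
F0 | step 1 | none | none
A1 | alternative 1 | 5-(tert-butyldimethylsilyloxy)-2-[4-(tert-butyldimethylsilyloxy)phenyl]-3,7-dimethoxy-4H-chromen-4-one | COc1cc(O[Si](C)(C)C(C)(C)C)c2c(=O)c(OC)c(-c3ccc(O[Si](C)(C)C(C)(C)C)cc3)oc2c1
A2 | alternative 1 | 3,4-bis(tert-butyldimethylsilyloxy)-2-[4-(tert-butyldimethylsilyloxy)phenyl]-6-methoxy-1-benzofuran | COc1cc(O[Si](C)(C)C(C)(C)C)c2c(O[Si](C)(C)C(C)(C)C)c(-c3ccc(O[Si](C)(C)C(C)(C)C)cc3)oc2c1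
A3 | alternative 1 | 3-chloro-3-methoxy-3H-diazirine | COC1(Cl)N=N1
A4 | alternative 2 | 5-fluoro-3,7-dimethoxy-2-[4-(3-methylbut-2-enyloxy)phenyl]-4H-chromen-4-one | COc1cc(F)c2c(=O)c(OC)c(-c3ccc(OCC=C(C)C)cc3)oc2c1
A5 | alternative 2 | 1-(2,6-difluoro-4-methoxyphenyl)-2-methoxy-3-[4-(3-methylbut-2-enyloxy)phenyl]propane-1,3-dione | COc1cc(F)c(C(=O)C(OC)C(=O)c2ccc(OCC=C(C)C)cc2)c(F)c1
A6 | alternative 3 | 2-[4-(benzyloxy)phenyl]-3,5,7-trimethoxy-4H-chromen-4-one | COc1cc(OC)c2c(=O)c(OC)c(-c3ccc(OCc4ccccc4)cc3)oc2c1
A7 | alternative 3 | (E)-3-[4-(benzyloxy)phenyl]-3-(3,5-dimethoxyphenoxy)-2-methoxyprop-2-enoic acid | CO/C(C(=O)O)=C(/Oc1cc(OC)cc(OC)c1)c1ccc(OCc2ccccc2)cc1
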